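**Assumptions:** (E,E)-farnesyl acetate and 4-methoxy-3-methylphenol are purchased. Reagents are named with SMILES where they add atoms, but are not numbered. The cinchona catalyst pseudoenantiomer is chosen to give the (1R,6S)-epoxide in 7.

## Retrosynthetic overview
1. Target ← TBDPS removal ← C1 acetylation ← Luche 1,2-reduction of epoxy-ene-dione **8**, with hydride delivered anti to the epoxide.
2. **8** ← acid hydrolysis of the ketal in epoxy quinone monoketal **7** ← asymmetric Weitz–Scheffer epoxidation of quinone monoketal **6**, which sets the quaternary C5 and C6 of the epoxide.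
3. **6** ← PIDA/MeOH oxidative dearomatization of farnesylphenol **5**. The only ring is the original arene, so aromaticity is broken once, and the planar dienone is then desymmetrized.
4. **5** ← ortho-selective Friedel–Crafts farnesylation of phenol **4** with the 12-OTBDPS-farnesyl acetate **3** ← SeO₂ terminal allylic oxidation of farnesyl acetate **1**.

## Route

**Step 1**
Reactants: **1** (2E,6E)-farnesyl acetate
Product: **2** (2E,6E,10E)-12-hydroxyfarnesyl acetate
Conditions: SeO₂ (5 mol%), salicylic acid (5 mol%), TBHP (2 equiv), CH₂Cl₂, 0 °C→rt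
Reagents that add atoms: tert-butyl hydroperoxide CC(C)(C)OO (oxygen source)
Why: Sharpless–Umbreit SeO₂/TBHP allylic oxidation attacks the terminal (E)-methyl of the alkene farthest from the electron-withdrawing OAc, giving the (E)-allylic alcohol. Yields are modest, so the 12-OH product is separated from the aldehyde and regioisomers.

**Step 2**
Reactants: **2**
Product: **3** 12-(tert-butyldiphenylsilyloxy)farnesyl acetate
Conditions: TBDPSCl (1.2 equiv), imidazole, DMF, rt
Reagents that add atoms: TBDPSCl, CC(C)(C)[Si](Cl)(c1ccccc1)c1ccccc1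
Why: Silylation of the primary alcohol. TBDPS is chosen because it survives the BF₃ and aqueous acid steps below.

**Step 3**
Reactants: **3**; **4** 4-methoxy-3-methylphenol
Product: **5** 2-[(2E,6E,10E)-12-(TBDPSO)-3,7,11-trimethyldodeca-2,6,10-trien-1-yl]-4-methoxy-5-methylphenol
Conditions: **4** (3 equiv), BF₃·OEt₂ (0.3 equiv), CH₂Cl₂, –20→0 °C
Reagents that add atoms: none
Why: Friedel–Crafts allylation. The OH-bound Lewis acid delivers the farnesyl cation ortho to OH, and the site para to the methyl is electronically favored and unhindered, while the site between OH and Me is hindered. Attack at the primary terminus gives the linear (E)-farnesyl. There are no stereocenters.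

**Step 4**
Reactants: **5**
Product: **6** 4,4-dimethoxy-3-methyl-6-farnesyl(12-OTBDPS)cyclohexa-2,5-dien-1-one (quinone monoketal; farnesyl α to the carbonyl, ketal flanked by the methyl-bearing alkene)
Conditions: PhI(OAc)₂ (1.1 equiv), NaHCO₃, MeOH, 0 °C, 30 min
Reagents that add atoms: methanol, CO (gives the second OMe)
Why: Oxidative dearomatization of a p-methoxyphenol (Kita/Swenton) via a phenoxenium ion trapped by MeOH at the OMe-bearing carbon. The phenol oxygen becomes the C4 ketone and the para carbon is masked as a ketal. This leaves one enone whose β-carbon C6 is an unhindered CH, while the other enone has a methyl-blocked β-carbon.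

**Step 5**
Reactants: **6**
Product: **7** (1R,6S)-5,5-dimethoxy-4-methyl-1-[farnesyl-12-OTBDPS]-7-oxabicyclo[4.1.0]hept-3-en-2-one
Conditions: N-(9-anthracenylmethyl)dihydrocinchonidinium or N-(9-anthracenylmethyl)dihydrocinchoninium bromide (10 mol%, pseudoenantiomer chosen for 1R,6S), 30% aq. H₂O₂ (10 equiv), K₂CO₃, toluene, 0 °C, 24 h
Reagents that add atoms: hydrogen peroxide, OO (one O is retained as the epoxide oxygen)
Why: Weitz–Scheffer epoxidation, with HOO⁻ adding only at unhindered C6 and then 3-exo ring closure. **Proposed new method:** a chiral ammonium–hydroperoxide ion pair should attack one enantiotopic face of the planar dienone; the closest known reactions are cinchona phase-transfer epoxidation of enones and naphthoquinones, and Weitz–Scheffer epoxidation of quinone monoketals. This step sets C5 (quaternary) and C6 with cis-epoxide geometry, and the farnesyl alkenes are inert to nucleophilic peroxide.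

**Step 6**
Reactants: **7**
Product: **8** (1R,6S)-4-methyl-1-[farnesyl-12-OTBDPS]-7-oxabicyclo[4.1.0]hept-3-ene-2,5-dione
Conditions: TFA (3 equiv), THF/H₂O (4:1), 0 °C→rt
Reagents that add atoms: water, O
Why: Acid hydrolysis of the dimethyl ketal to the ketone (as with quinone monoketals). The epoxide is deactivated by the adjacent carbonyl and TBDPS tolerates these conditions. The epoxide stereocenters are untouched.

**Step 7**
Reactants: **8**
Product: **9** (1R,5R,6R)-5-hydroxy-4-methyl-1-[farnesyl-12-OTBDPS]-7-oxabicyclo[4.1.0]hept-3-en-2-one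
Conditions: NaBH₄ (0.6 equiv), CeCl₃·7H₂O (1.1 equiv), MeOH/CH₂Cl₂, –78 °C
Reagents that add atoms: none (hydride only)
Why: Luche 1,2-reduction at the C5 ketone, which is less hindered than the ketone next to the quaternary epoxide carbon. Felkin–Anh-type attack anti to the epoxide C–O bond puts OH cis to the epoxide oxygen, as required in the target. This sets the C5 carbinol stereocenter.

**Step 8**
Reactants: **9**
Product: **10** the C5 acetate of **9** (1R,5R,6R; OTBDPS retained)
Conditions: Ac₂O, DMAP (cat.), pyridine, CH₂Cl₂, 0 °C
Reagents that add atoms: acetic anhydride, CC(=O)OC(C)=O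
Why: Acylation of the secondary allylic alcohol with retention of configuration.

**Step 9**
Reactants: **10**
Product: **11** yanuthone L
Conditions: HF·pyridine, pyridine/THF, 0 °C→rt
Reagents that add atoms: none (only loses TBDPS)
Why: Fluoride cleavage of the primary silyl ether under buffered, near-neutral conditions that spare the acetate, epoxide and enone. No stereocenter is affected.

## Compound list
1 | (2E,6E)-farnesyl acetate | CC(=O)OC/C=C(\C)CC/C=C(\C)CCC=C(C)C | starting material
2 | (2E,6E,10E)-12-hydroxyfarnesyl acetate | CC(=O)OC/C=C(\C)CC/C=C(\C)CC/C=C(\C)CO | intermediate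
3 | 12-OTBDPS-farnesyl acetate | CC(=O)OC/C=C(\C)CC/C=C(\C)CC/C=C(\C)CO[Si](c1ccccc1)(c1ccccc1)C(C)(C)C | intermediate
4 | 4-methoxy-3-methylphenol | COc1ccc(O)cc1C | starting material
5 | farnesylphenol | COc1cc(C/C=C(\C)CC/C=C(\C)CC/C=C(\C)CO[Si](c2ccccc2)(c2ccccc2)C(C)(C)C)c(O)cc1C | intermediate
6 | quinone monoketal | COC1(OC)C(C)=CC(=O)C(C/C=C(\C)CC/C=C(\C)CC/C=C(\C)CO[Si](c2ccccc2)(c2ccccc2)C(C)(C)C)=C1 | intermediate
7 | epoxy quinone monoketal | COC1(OC)C(C)=CC(=O)[C@]2(C/C=C(\C)CC/C=C(\C)CC/C=C(\C)CO[Si](c3ccccc3)(c3ccccc3)C(C)(C)C)O[C@H]12 | intermediate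
8 | epoxy-ene-dione | O=C1C(C)=CC(=O)[C@]2(C/C=C(\C)CC/C=C(\C)CC/C=C(\C)CO[Si](c3ccccc3)(c3ccccc3)C(C)(C)C)O[C@H]12 | intermediate
9 | epoxy hydroxy-enone | O[C@@H]1C(C)=CC(=O)[C@]2(C/C=C(\C)CC/C=C(\C)CC/C=C(\C)CO[Si](c3ccccc3)(c3ccccc3)C(C)(C)C)O[C@H]12 | intermediate
10 | epoxy acetoxy-enone (TBDPS ether) | CC(=O)O[C@@H]1C(C)=CC(=O)[C@]2(C/C=C(\C)CC/C=C(\C)CC/C=C(\C)CO[Si](c3ccccc3)(c3ccccc3)C(C)(C)C)O[C@H]12 | intermediate
11 | yanuthone L | CC(=O)O[C@@H]1C(C)=CC(=O)[C@]2(C/C=C(\C)CC/C=C(\C)CC/C=C(\C)CO)O[C@H]12 | target

## Totals
Total steps: 9. Longest linear sequence: 9 (from farnesyl acetate; the phenol is purchased).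

## Three steps most likely to fail
1. **Step 5, asymmetric epoxidation.** The ee and yield for an α-substituted, cross-conjugated quinone monoketal are unproven. Fallback: reduce the dienone carbonyl of **6** with a CBS catalyst to a chiral dienol. Then do a VO(acac)₂/TBHP hydroxyl-directed epoxidation of the C5=C6 alkene, and re-oxidize the carbinol with Dess–Martin periodinane to rejoin at **7**.
2. **Step 3, Friedel–Crafts farnesylation.** Risks are E/Z scrambling, branched (γ) attack, chromane cyclization, and regioisomers. Fallback: brominate **4** ortho to OH with NBS/iPr₂NH. Then use phenoxide-directed Li/Br exchange (2 equiv t-BuLi) and CuI-catalysed SN2 coupling with the 12-OTBDPS-farnesyl bromide, made from the free alcohol with PBr₃.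
3. **Step 7, facial selectivity and chemoselectivity of the reduction.** If the alcohol forms trans to the epoxide, or C4 is reduced, the outcome is wrong. Fallback: separate the trans-alcohol and invert it with AcOH/DIAD/PPh₃ (Mitsunobu), delivering the cis-acetate directly in place of step 8.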